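**Retrosynthetic overview**
- Feature: in the pyrrole ring, C2 carries Br and is bonded only to N1 and C3. It therefore corresponds to an isocyanide carbon that has taken up Br2 (an N1=C2Br2 unit).
- Last disconnection: C3–H comes from C3–CO2tBu. The ester is a traceless activating group, removed by acid as isobutene and then CO2.
- Key disconnection: C2–C3. The ester-stabilised benzylic carbanion (future C3) attacks the N=CBr2 carbon and one bromide leaves. The benzene ring is bought, and the pyrrole ring is the only ring formed.
- N=CBr2 comes from isocyanide + Br2, and the isocyanide from the formamide, the amine and the nitroarene. The CH2CO2tBu arm comes from a malonate SNAr on 1,5-dibromo-2-fluoro-3-nitrobenzene, which already carries the future C4–Br and C6–Br.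

Key step: step 9

Assumption: like other isocyanide dibromides, 12 is sensitive to heat and moisture, so it is carried on as the cold crude residue of step 8 without purification.

**Step 1**
Reactants: 1 4-bromo-1-fluoro-2-nitrobenzene
Product: 2 1,5-dibromo-2-fluoro-3-nitrobenzene
Conditions: NBS (1.2 equiv), conc. H2SO4, 60 °C
Reagents that add atoms: N-bromosuccinimide, O=C1CCC(=O)N1Br
Why: Electrophilic aromatic bromination with acid-activated NBS, the usual method for deactivated arenes, should go to C6 of 1, the only free position that is ortho to fluorine and meta to the nitro group, whereas C3 and C5 are ortho or para to NO2.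

**Step 2**
Reactants: 2 1,5-dibromo-2-fluoro-3-nitrobenzene; 3 diethyl malonate
Product: 4 diethyl 2-(2,4-dibromo-6-nitrophenyl)malonate
Conditions: K2CO3 (2.5 equiv), DMF, 50 °C; then 1 M HCl
Reagents that add atoms: diethyl malonate (3), CCOC(=O)CC(=O)OCC
Why: Nucleophilic aromatic substitution (SNAr, addition–elimination) should occur only at the C–F carbon, which is ortho to NO2 and bears the best leaving group, while both C–Br carbons are meta to NO2 and are not activated.

**Step 3**
Reactants: 4 diethyl 2-(2,4-dibromo-6-nitrophenyl)malonate
Product: 6 2-(2,4-dibromo-6-nitrophenyl)acetic acid, via 2-(2,4-dibromo-6-nitrophenyl)malonic acid 5 (not isolated)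
Conditions: 6 M HCl/AcOH (1:1), reflux
Reagents that add atoms: water, O
Why: Acid-catalysed ester hydrolysis followed by thermal decarboxylation of the arylmalonic acid (malonic ester synthesis) is routine, and the nitro and aryl bromide groups are inert to hot aqueous acid.

**Step 4**
Reactants: 6 2-(2,4-dibromo-6-nitrophenyl)acetic acid
Product: 7 tert-butyl 2-(2,4-dibromo-6-nitrophenyl)acetate
Conditions: Cl3CC(=NH)OtBu (2 equiv), CH2Cl2, rt
Reagents that add atoms: tert-butyl 2,2,2-trichloroacetimidate, CC(C)(C)OC(=N)C(Cl)(Cl)Cl
Why: Imidate esterification (tert-butyl cation transfer to the carboxylic acid) needs no base and so spares the acidic benzylic CH2, and it installs the ester that best resists the later ortho-amino group and still leaves with acid at the end.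

**Step 5**
Reactants: 7 tert-butyl 2-(2,4-dibromo-6-nitrophenyl)acetate
Product: 8 tert-butyl 2-(2-amino-4,6-dibromophenyl)acetate
Conditions: Fe powder (5 equiv), NH4Cl, EtOH/H2O (4:1), 60 °C, short contact; filtration, used at once
Reagents that add atoms: none
Why: Béchamp-type iron reduction at near-neutral pH converts NO2 into NH2 without touching C–Br or the acid-labile ester (hot formic acid would cleave it), and the bulky ester together with the weakly nucleophilic dibromoaniline should hold back lactamisation.

**Step 6**
Reactants: 8 tert-butyl 2-(2-amino-4,6-dibromophenyl)acetate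
Product: 9 tert-butyl 2-(2,4-dibromo-6-formamidophenyl)acetate
Conditions: HCO2H/Ac2O (premixed, 55 °C, 2 h, cooled), THF, 0 °C → rt
Reagents that add atoms: acetic formic anhydride, CC(=O)OC=O (made from formic acid, OC=O, and acetic anhydride, CC(=O)OC(C)=O)
Why: N-Formylation with the mixed anhydride is fast at 0 °C even for electron-poor anilines, transfers only the more electrophilic formyl group and caps the nitrogen before it can attack the ester.

**Step 7**
Reactants: 9 tert-butyl 2-(2,4-dibromo-6-formamidophenyl)acetate
Product: 10 tert-butyl 2-(2,4-dibromo-6-isocyanophenyl)acetate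
Conditions: POCl3 (1.2 equiv), Et3N (5 equiv), CH2Cl2, −30 → 0 °C; cold aq. NaHCO3
Reagents that add atoms: none
Why: Formamide dehydration (O-phosphorylation, then base-induced elimination) is the standard isocyanide synthesis, and Et3N at or below 0 °C is too weak a base to close the benzylic carbon onto the isocyanide prematurely.

**Step 8**
Reactants: 10 tert-butyl 2-(2,4-dibromo-6-isocyanophenyl)acetate; 11 bromine
Product: 12 tert-butyl 2-[2,4-dibromo-6-(dibromomethylideneamino)phenyl]acetate
Conditions: Br2 (1.0 equiv), CH2Cl2, −78 → −20 °C, dark, N2; concentrated cold, used crude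
Reagents that add atoms: bromine (11), BrBr
Why: α-Addition of a halogen to the divalent isocyanide carbon is the classical entry to isocyanide dihalides, and at low temperature it should far outrun substitution on the twice-brominated ring or bromination next to the non-enolised ester.

**Step 9**
Reactants: 12 tert-butyl 2-[2,4-dibromo-6-(dibromomethylideneamino)phenyl]acetate
Product: 14 tert-butyl 2,4,6-tribromo-1H-indole-3-carboxylate, via tert-butyl 2,4,6-tribromo-3H-indole-3-carboxylate 13 (not isolated)
Conditions: 12 in THF added over 1 h to LiN(SiMe3)2 (2.2 equiv), THF, −78 °C (final 0.02 M), → −20 °C; then AcOH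
Reagents that add atoms: none
Why: Proposed new method: LiN(SiMe3)2 is strong enough for a benzylic C–H whose enolate is twisted out of conjugation by two ortho substituents and too hindered to add to the imidoyl carbon as an amidine base or an alkoxide could, so it should convert 12 into its ester enolate, whose carbon attacks the N=CBr2 carbon and expels bromide (addition–elimination) to form C2–C3 and the 3H-indole 13. The closest known reaction types are the NaH- or Cu2O-mediated closure of ortho-isocyanophenylacetates to indole-3-carboxylates, the substitution of isocyanide dihalides by malonate-type carbanions, and the 5-endo-trig addition–elimination of ortho-amino β,β-difluorostyrenes to 2-fluoroindoles. The pyrrole ring closes in a formally 5-endo-trig mode at C=N, which should be feasible because the CBr2 carbon is strongly polarised and because lithium-assisted loosening of one C–Br bond moves the unit towards a bromonitrilium ion and gives the closure 5-endo-dig character. The second equivalent of base removes the very acidic C3–H of 13 and the AcOH quench protonates N1, so the sp3 C3 of 13 is racemic and transient and no stereocentre remains. The step needs C-attack over O-attack (five- against seven-membered ring), intramolecular closure over intermolecular substitution or bromine transfer to the enolate (inverse addition, high dilution, −78 °C), and a single substitution, which aromatisation secures because the remaining bromine becomes the unreactive C2–Br of an indolyl anion.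

**Step 10**
Reactants: 14 tert-butyl 2,4,6-tribromo-1H-indole-3-carboxylate
Product: 16 2,4,6-tribromo-1H-indole, via 2,4,6-tribromo-1H-indole-3-carboxylic acid 15 (not isolated)
Conditions: dry TFA/CH2Cl2 (1:1), 0 °C → rt, then 40 °C until gas evolution ends, N2, dark; cold aq. NaHCO3
Reagents that add atoms: none
Why: Acidolysis of the tert-butyl ester gives 15, and indole-3-carboxylic acids undergo acid-catalysed protodecarboxylation by ipso protonation at C3, helped here by relief of the crowding between the carboxyl group and its C2–Br and C4–Br neighbours, while exclusion of water protects C2–Br from solvolysis.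

**Compound list**
1 | 4-bromo-1-fluoro-2-nitrobenzene | O=[N+]([O-])c1cc(Br)ccc1F | starting material
2 | 1,5-dibromo-2-fluoro-3-nitrobenzene | O=[N+]([O-])c1cc(Br)cc(Br)c1F | intermediate
3 | diethyl malonate | CCOC(=O)CC(=O)OCC | starting material
4 | diethyl 2-(2,4-dibromo-6-nitrophenyl)malonate | CCOC(=O)C(C(=O)OCC)c1c(Br)cc(Br)cc1[N+](=O)[O-] | intermediate
5 | 2-(2,4-dibromo-6-nitrophenyl)malonic acid (not isolated) | OC(=O)C(C(=O)O)c1c(Br)cc(Br)cc1[N+](=O)[O-] | intermediate
6 | 2-(2,4-dibromo-6-nitrophenyl)acetic acid | OC(=O)Cc1c(Br)cc(Br)cc1[N+](=O)[O-] | intermediate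
7 | tert-butyl 2-(2,4-dibromo-6-nitrophenyl)acetate | CC(C)(C)OC(=O)Cc1c(Br)cc(Br)cc1[N+](=O)[O-] | intermediate
8 | tert-butyl 2-(2-amino-4,6-dibromophenyl)acetate | CC(C)(C)OC(=O)Cc1c(Br)cc(Br)cc1N | intermediate
9 | tert-butyl 2-(2,4-dibromo-6-formamidophenyl)acetate | CC(C)(C)OC(=O)Cc1c(Br)cc(Br)cc1NC=O | intermediate
10 | tert-butyl 2-(2,4-dibromo-6-isocyanophenyl)acetate | CC(C)(C)OC(=O)Cc1c(Br)cc(Br)cc1[N+]#[C-] | intermediate
11 | bromine | BrBr | starting material
12 | tert-butyl 2-[2,4-dibromo-6-(dibromomethylideneamino)phenyl]acetate | CC(C)(C)OC(=O)Cc1c(Br)cc(Br)cc1N=C(Br)Br | intermediate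
13 | tert-butyl 2,4,6-tribromo-3H-indole-3-carboxylate (racemic, not isolated) | CC(C)(C)OC(=O)C1C(Br)=Nc2cc(Br)cc(Br)c12 | intermediate
14 | tert-butyl 2,4,6-tribromo-1H-indole-3-carboxylate | CC(C)(C)OC(=O)c1c(Br)[nH]c2cc(Br)cc(Br)c12 | intermediate
15 | 2,4,6-tribromo-1H-indole-3-carboxylic acid (not isolated) | OC(=O)c1c(Br)[nH]c2cc(Br)cc(Br)c12 | intermediate
16 | 2,4,6-tribromo-1H-indole | Brc1cc(Br)c2cc(Br)[nH]c2c1 | target

**Step count**
Total step count: 10. Longest linear sequence: 10 (steps 1–10 from 1).

**Steps most likely to fail**

Step 9 (proposed new method).
- What may go wrong: the enolate may abstract bromine from the N=CBr2 group of a second molecule instead of attacking its carbon, the amide base may add to the imidoyl carbon, or the 5-endo closure may be so slow that oligomerisation and hydrolysis take over.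
- Fallback (known chemistry): it sets out from nitro acid 6. Fe powder in AcOH at 90 °C reduces the nitro group to 2-(2-amino-4,6-dibromophenyl)acetic acid F1. This lactamises in the same flask to 4,6-dibromo-1,3-dihydro-2H-indol-2-one F2.
- Deoxybromination of the lactam with POBr3 and imidazole in 1,2-dichloroethane at reflux then aromatises it. The route is rejoined at target 16.

Step 10.
- What may go wrong: ipso protonation at C3 of this electron-poor indole may be too slow at temperatures that C2–Br tolerates, so that long acid contact brings solvolysis at C2, bromine migration or oligomerisation.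
- Fallback: it sets out from acid 15, isolated by stopping the TFA treatment at room temperature and evaporating.
- Proton-driven decarboxylation is replaced by metal-mediated protodecarboxylation through an indolyl–silver species: Ag2CO3 (10 mol %), AcOH (5 mol %), DMSO, 100–120 °C. The route is rejoined at 16.

Step 8.
- What may go wrong: the adduct may revert to isocyanide and bromine on concentration, hydrolyse with traces of water, or suffer competing bromination at the benzylic position.
- Fallback: it sets out from isocyanide 10 and brings in the C2 bromine after ring closure. NaH in DMF at 0 °C closes 10 to tert-butyl 4,6-dibromo-1H-indole-3-carboxylate F3, formed as its sodium salt. Boc2O traps this in the same flask as di-tert-butyl 4,6-dibromo-1H-indole-1,3-dicarboxylate F4.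
- Directed magnesiation at C2, between the two carbonyl groups, uses TMPMgCl·LiCl in THF at −40 °C. A quench with BrCl2CCCl2Br gives di-tert-butyl 2,4,6-tribromo-1H-indole-1,3-dicarboxylate F5.
- The TFA conditions of step 10 remove the N-Boc group and the ester tert-butyl group. The route is rejoined at 15 and proceeds to 16.

**Further compounds**
F1 | step 9 | 2-(2-amino-4,6-dibromophenyl)acetic acid | Nc1cc(Br)cc(Br)c1CC(=O)O
F2 | step 9 | 4,6-dibromo-1,3-dihydro-2H-indol-2-one | O=C1Cc2c(Br)cc(Br)cc2N1
F0 | step 10 | none | none
F3 | step 8 | tert-butyl 4,6-dibromo-1H-indole-3-carboxylate | CC(C)(C)OC(=O)c1c[nH]c2cc(Br)cc(Br)c12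
F4 | step 8 | di-tert-butyl 4,6-dibromo-1H-indole-1,3-dicarboxylate | CC(C)(C)OC(=O)c1cn(C(=O)OC(C)(C)C)c2cc(Br)cc(Br)c12
F5 | step 8 | di-tert-butyl 2,4,6-tribromo-1H-indole-1,3-dicarboxylate | CC(C)(C)OC(=O)c1c(Br)n(C(=O)OC(C)(C)C)c2cc(Br)cc(Br)c12
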